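**Minutes of the meeting on the flask**

A leftover opened the meeting: at 5.00 h the dawn run held 5.50 mM less target than its charge allows, and the chair asked how much the flask would leave unconverted.

the same everywhere: gas phase 19 mM (held)
- dawn: substrate 0.050 M; run made earlier
- autumn: substrate 0.075 M; run made earlier
- flask: substrate 0.10 M; time 5.0 h

| run | time / h | target / % |
|---|---|---|
| dawn | 0.417 | 6 |
| dawn | 0.667 | 14 |
| dawn | 1.00 | 22 |
| dawn | 1.33 | 31 |
| dawn | 2.00 | 50 |
| dawn | 3.00 | 69 |
| dawn | 5.00 | 89 |
| autumn | 0.417 | 7 |
| autumn | 0.667 | 13 |
| autumn | 1.00 | 15 |
| autumn | 1.33 | 24 |
| autumn | 2.00 | 36 |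
| autumn | 3.00 | 50 |
| autumn | 5.00 | 81 |

(standard deviation of a reading: 1.5 percentage points)

* target at 5.0 h, in percent of the substrate charged
* concentration of dissolved gas in solution at 5.0 h, in percent of saturation

- the numbers in the tables scatter by 1.5 percentage points (one standard deviation)
- at the start none of the gas phase is in solution

The analyst proposed reading the runs in mM instead of percent. Dawn made 12.5 mM/h on average up to 2.00 h, and autumn made 12.5 mM/h up to 3.00 h, the same pace from a larger charge.

The process chemist argued that a pace which ignores the charge points to the gas crossing into solution as the rate-limiting step. She proposed freezing this reading, with its scatter, as the gas pace, the target made per litre per hour while that crossing sets the pace.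

I reckoned for the minutes that the flask, at this gas pace, reaches 62.5 % by 5.0 h. That leaves 37.5 mM of the flask's charge not turned to target, and the autumn run still kept the pace with 37.5 mM of its charge not turned to target at 3.00 h.

The forecast, a little higher than my figure, gave 64 % of target and 12 % of saturation, on the ground that “This looks like gas-transfer limitation.”

**Result**

The flask gives 64.1 % of target and 7.33 % of saturation at 5.0 h, and the most the transfer can deliver by then into a solution kept empty is 71.8 % of the substrate charged.

    substrate + dissolved gas → target (k = 0.0700 /M/s)
    dissolved gas + target → over-reacted product (k = 0.00270 /M/s)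
    gas phase ⇌ dissolved gas, rate k3*(csat - [dissolved gas]) (kL = 2.10 × 10⁻⁴ /s)

The flask's mean pace of 12.8 mM/h lies close to the gas pace of 12.5 mM/h. For the neighbouring flask read at 80 min, the gas pace reckons 16.7 %, and that flask stands at 17.8 %.

All runs stem from a simulated flask with made-up constants, noise included.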